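Ring D is taken apart at two bonds, C5'–C(=O) and O4'–CMe2, which makes it a five-carbon 3-methylbut-2-enoyl unit hung between the 4'-oxygen and C5' of ring B. Rings A, B and C, with the (S)-configured C2, then come intact from natural (S)-homoeriodictyol. In one photochemical operation the acyl group of a 4'-O-(3-methylbut-2-enoyl) ester is transferred to C5', the only hydrogen-bearing carbon ortho or para to O4' (C3' carries OMe, C1' carries ring C), and the unmasked 4'-phenol closes ring D on the enone. The precursor is the 7-O-benzyl, 5-hydroxy-free 4'-ester; benzyl and methyl ethers fall together at the end.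

Key step: step 3

Remarks
- Numbering: flavanone numbering is used (ring A: C5–C8; ring C: O1, C2–C4; ring B: C1'–C6'; ring D: the new pyranone).
- Structure: the oxygen substituent beside the ring D oxygen (OMe in 7, OH in 8) sits on ring B at C3' (C8 in chromanone numbering). Ring D itself carries only the gem-dimethyl carbon and the ketone.
- Assumption: commercial (S)-homoeriodictyol is taken as configurationally pure at C2; this should be confirmed by chiral HPLC, and the same assay applied to 7 and 8.
- Design: the 5-hydroxyl is deliberately left free, so that ring A keeps its hydrogen-bonded hydroxy-ketone as a harmless sink for absorbed light. The irradiation is run base-free, and the amine is added only after the lamp is off.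

Step 1
Reactants: 1 (S)-homoeriodictyol; 2 benzyl alcohol
Product: 3 (2S)-7-(benzyloxy)-5-hydroxy-2-(4-hydroxy-3-methoxyphenyl)chroman-4-one
Conditions: BnOH (1.05 equiv), PPh3, DIAD, THF, 0 °C → rt
Reagents that add atoms: benzyl alcohol (compound 2), OCc1ccccc1
Why: Mitsunobu O-alkylation, in which the 7-hydroxyl (a vinylogous acid para to the C4 carbonyl and by far the most acidic phenol) protonates the betaine and attacks the benzyloxyphosphonium ion, while the 5-hydroxyl is locked in a hydrogen bond to C4=O and the 4'-hydroxyl is an ordinary guaiacol-type phenol; the near-neutral medium should leave C2 untouched.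

Step 2
Reactants: 3 (2S)-7-(benzyloxy)-5-hydroxy-2-(4-hydroxy-3-methoxyphenyl)chroman-4-one; 4 3-methylbut-2-enoyl chloride
Product: 5 4-[(2S)-7-(benzyloxy)-5-hydroxy-4-oxochroman-2-yl]-2-methoxyphenyl 3-methylbut-2-enoate
Conditions: pyridine, CH2Cl2, 0 °C
Reagents that add atoms: 3-methylbut-2-enoyl chloride (compound 4), CC(C)=CC(=O)Cl
Why: Pyridine-mediated O-acylation through the acylpyridinium ion, in which the 4'-hydroxyl is the only unchelated phenol left; pyridine instead of a trialkylamine avoids the vinylketene pathway to the deconjugated 3-methylbut-3-enoate and is too weak a base to open ring C.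

Step 3
Reactants: 5 4-[(2S)-7-(benzyloxy)-5-hydroxy-4-oxochroman-2-yl]-2-methoxyphenyl 3-methylbut-2-enoate
Product: 7 (2S)-7-(benzyloxy)-5-hydroxy-2-(8-methoxy-2,2-dimethyl-4-oxochroman-6-yl)chroman-4-one, via ortho-hydroxyaryl enone 6 (not isolated)
Conditions: hν (254 nm, quartz), degassed MeCN (ca. 5 mM), 20 °C; lamp off, then Et3N (0.5 equiv), rt, dark
Reagents that add atoms: none
Why: Excitation of the ring B aryl ester should break the O4'–acyl bond homolytically to a solvent-caged 4'-phenoxyl/3-methylbut-2-enoyl radical pair, which recombines at C5' and tautomerises to the ortho-hydroxyaryl enone 6; in the dark the amine then lets the 4'-phenol add to the β,β-dimethyl enone to give 7. The closest known reaction type is the photo-Fries rearrangement of aryl 3-methylbut-2-enoates followed by intramolecular oxa-Michael addition, an established entry to 2,2-dimethylchroman-4-ones. Ring D closes in the 6-endo-trig mode, O4' attacking the β-carbon with both alkene carbons inside the new ring. No stereocentre is formed, since the new quaternary carbon bears two methyl groups, and C2 is not involved because the step uses no acid and only a weak amine that cannot enolise C3. The step needs acyl delivery to C5' alone, which the substrate secures because C3' (OMe) and C1' (ring C) are the only other positions ortho or para to O4' and both are substituted; recombination there cannot tautomerise and should revert. It also needs ring A to stay passive, which the retained 5-OH···O=C4 hydrogen bond should secure by dissipating excitation through proton transfer, helped by 254 nm light (where this chromophore is expected to absorb least) and by base-free irradiation (so that photoenolisation of the enoate reverts instead of deconjugating).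

Step 4
Reactants: 7 (2S)-7-(benzyloxy)-5-hydroxy-2-(8-methoxy-2,2-dimethyl-4-oxochroman-6-yl)chroman-4-one
Product: 8 (2S)-5,7-dihydroxy-2-(8-hydroxy-2,2-dimethyl-4-oxochroman-6-yl)chroman-4-one
Conditions: BBr3 (excess), CH2Cl2, −78 → 0 °C; then H2O, 0 °C
Reagents that add atoms: none
Why: Boron tribromide ether cleavage, in which the benzyl ether ionises readily and bromide attacks the methyl group of the boron-complexed C3' ether, while both pyran oxygens are weakly basic vinylogous-ester oxygens, a retro-oxa-Michael opening of ring D would reclose on acidic work-up without stereochemical cost, and the acylated ring B no longer stabilises a benzylic cation at C2.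

Compound list
1 | (S)-homoeriodictyol, (2S)-5,7-dihydroxy-2-(4-hydroxy-3-methoxyphenyl)chroman-4-one | COc1cc([C@@H]2CC(=O)c3c(O)cc(O)cc3O2)ccc1O | starting material
2 | benzyl alcohol | OCc1ccccc1 | starting material
3 | (2S)-7-(benzyloxy)-5-hydroxy-2-(4-hydroxy-3-methoxyphenyl)chroman-4-one | COc1cc([C@@H]2CC(=O)c3c(O)cc(OCc4ccccc4)cc3O2)ccc1O | intermediate
4 | 3-methylbut-2-enoyl chloride | CC(C)=CC(=O)Cl | starting material
5 | 4-[(2S)-7-(benzyloxy)-5-hydroxy-4-oxochroman-2-yl]-2-methoxyphenyl 3-methylbut-2-enoate | CC(C)=CC(=O)Oc1ccc([C@@H]2CC(=O)c3c(O)cc(OCc4ccccc4)cc3O2)cc1OC | intermediate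
6 | (2S)-7-(benzyloxy)-5-hydroxy-2-[4-hydroxy-3-methoxy-5-(3-methylbut-2-enoyl)phenyl]chroman-4-one | CC(C)=CC(=O)c1cc([C@@H]2CC(=O)c3c(O)cc(OCc4ccccc4)cc3O2)cc(OC)c1O | intermediate
7 | (2S)-7-(benzyloxy)-5-hydroxy-2-(8-methoxy-2,2-dimethyl-4-oxochroman-6-yl)chroman-4-one | CC1(C)CC(=O)c2cc([C@@H]3CC(=O)c4c(O)cc(OCc5ccccc5)cc4O3)cc(OC)c2O1 | intermediate
8 | (2S)-5,7-dihydroxy-2-(8-hydroxy-2,2-dimethyl-4-oxochroman-6-yl)chroman-4-one | CC1(C)CC(=O)c2cc([C@@H]3CC(=O)c4c(O)cc(O)cc4O3)cc(O)c2O1 | target

Total step count: 4. Longest linear sequence: 4 steps (1 → 3 → 5 → 7 → 8).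

Steps most likely to fail

Step 3.
- What may go wrong: the light may be taken up mainly by the ring A hydroxy-ketone and, as conversion rises, by 6 (inner filter), or the excited ester may pass its energy to ring A before the O–acyl bond breaks, so that conversion stalls. Escape of the radical pair from the solvent cage would return phenol 3, which can be fed back into step 2. Long irradiation could open ring C at O1–C2 and erode the C2 configuration, or shift the benzyl group photochemically.
- Fallback: it sets out from 3 and builds ring D thermally. Copper-catalysed O-propargylation of the 4'-hydroxyl (3-chloro-3-methylbut-1-yne, CuCl2 cat., DBU, MeCN, 0 °C) should give (2S)-7-(benzyloxy)-5-hydroxy-2-{3-methoxy-4-[(2-methylbut-3-yn-2-yl)oxy]phenyl}chroman-4-one F1. Heating in xylene at about 140 °C should trigger the aryl propargyl Claisen rearrangement, hydrogen shift and 6π oxa-electrocyclisation; this can only use C5' and gives (2S)-7-(benzyloxy)-5-hydroxy-2-(8-methoxy-2,2-dimethyl-2H-chromen-6-yl)chroman-4-one F2. Mukaiyama hydration (Co(acac)2 cat., PhSiH3, O2, THF) places oxygen on the benzylic carbon through the benzylic radical and gives (2S)-7-(benzyloxy)-5-hydroxy-2-(4-hydroxy-8-methoxy-2,2-dimethylchroman-6-yl)chroman-4-one F3 as both carbinol epimers. Oxidation of this benzylic alcohol with MnO2 in CH2Cl2 comes back to the route at 7.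

Step 4.
- What may go wrong: Lewis-acid-induced opening of ring C to the chalcone with unselective reclosure would erode the C2 configuration. The methyl ether may be cleaved incompletely at the temperature that C2 tolerates. Ring D may open by retro-oxa-Michael reaction and fail to reclose fully on work-up.
- Fallback: it sets out from 7 and removes the two ethers separately by two different mechanisms, so that the benzyl group never meets a Lewis acid. Hydrogenolysis (H2, 1 atm, 10% Pd/C, EtOAc, rt) should give (2S)-5,7-dihydroxy-2-(8-methoxy-2,2-dimethyl-4-oxochroman-6-yl)chroman-4-one F4. The methyl ether is then cleaved by a hard-acid/soft-nucleophile pair (AlCl3, NaI, MeCN, 0 °C → rt), iodide attacking the methyl group of the aluminium-bound ether. This comes back to the route at 8.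

Step 1.
- What may go wrong: loss of site selectivity, with benzylation of the 4'-hydroxyl in addition to or instead of the 7-hydroxyl, and co-elution of the regioisomers with Ph3PO.
- Fallback: it sets out from 1 and inverts the order of events. Acylation of both unchelated phenols with 4 (2.2 equiv, pyridine, CH2Cl2, 0 °C) should give 4-[(2S)-5-hydroxy-7-(3-methylbut-2-enoyloxy)-4-oxochroman-2-yl]-2-methoxyphenyl 3-methylbut-2-enoate F5. The ring A ester, being the ester of a vinylogous acid, is much the more activated one and should be removed selectively by imidazole-catalysed methanolysis (imidazole, MeOH/THF, rt) to give 4-[(2S)-5,7-dihydroxy-4-oxochroman-2-yl]-2-methoxyphenyl 3-methylbut-2-enoate F6. Mitsunobu benzylation with 2 (PPh3, DIAD, THF, 0 °C → rt) then has only the 7-hydroxyl to react with and comes back to the route at 5, bypassing 3.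

Further compounds
F1 | step 3 | (2S)-7-(benzyloxy)-5-hydroxy-2-{3-methoxy-4-[(2-methylbut-3-yn-2-yl)oxy]phenyl}chroman-4-one | C#CC(C)(C)Oc1ccc([C@@H]2CC(=O)c3c(O)cc(OCc4ccccc4)cc3O2)cc1OC
F2 | step 3 | (2S)-7-(benzyloxy)-5-hydroxy-2-(8-methoxy-2,2-dimethyl-2H-chromen-6-yl)chroman-4-one | CC1(C)C=Cc2cc([C@@H]3CC(=O)c4c(O)cc(OCc5ccccc5)cc4O3)cc(OC)c2O1
F3 | step 3 | (2S)-7-(benzyloxy)-5-hydroxy-2-(4-hydroxy-8-methoxy-2,2-dimethylchroman-6-yl)chroman-4-one, both carbinol epimers | CC1(C)CC(O)c2cc([C@@H]3CC(=O)c4c(O)cc(OCc5ccccc5)cc4O3)cc(OC)c2O1
F4 | step 4 | (2S)-5,7-dihydroxy-2-(8-methoxy-2,2-dimethyl-4-oxochroman-6-yl)chroman-4-one | CC1(C)CC(=O)c2cc([C@@H]3CC(=O)c4c(O)cc(O)cc4O3)cc(OC)c2O1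
F5 | step 1 | 4-[(2S)-5-hydroxy-7-(3-methylbut-2-enoyloxy)-4-oxochroman-2-yl]-2-methoxyphenyl 3-methylbut-2-enoate | CC(C)=CC(=O)Oc1ccc([C@@H]2CC(=O)c3c(O)cc(OC(=O)C=C(C)C)cc3O2)cc1OC
F6 | step 1 | 4-[(2S)-5,7-dihydroxy-4-oxochroman-2-yl]-2-methoxyphenyl 3-methylbut-2-enoate | CC(C)=CC(=O)Oc1ccc([C@@H]2CC(=O)c3c(O)cc(O)cc3O2)cc1OC
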